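## Structural features

The target is a germacranolide, numbered here C1–C15. Its cyclodeca-1(10),4-diene carries a Z-C1=C10 and an E-C4=C5 trisubstituted alkene, 1,5-related through C2–C3, and an α-methylene-γ-butyrolactone (O6, C12, C11=C13) trans-fused at C6–C7. C6, C7 and C8 form a contiguous stereotriad (all R) in which O8 is cis to C11 and O6 is trans to it. The allylic carbinol C2 (S) stands alone on the far side of the ring. O8 carries the ester of (2R,3R)-2-(hydroxymethyl)-3-methyloxirane-2-carboxylic acid, whose fully substituted C2′ and C3′ are adjacent and whose methyl is cis to the carboxyl. Fragile groups are the exocyclic enoate (Michael acceptor), the glycidic ester, the 1,5-diene (Cope rearrangement, transannular cyclisation) and the pairing of a cis 8-oxygen with the 6,12-lactone (translactonisation to the cis 8,12-lactone). The real difficulty is a ten-membered ring with two trisubstituted alkenes of opposite geometry next to a stereotriad. The key step uses the 1,5-relationship of the alkenes. By formal metathesis C1=C10/C4=C5 become C1=C4 of a four-membered ring (C1–C4 with O2) and C5=C10 of a six-membered enone (C5–C10 with the C6 carbonyl, the C7 arm and O8). Light then makes the σ bonds C1–C10 and C4–C5, and heat later breaks C1–C4 and C5–C10.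

## Logic of the disconnections

**37 ⇒ 36.** The two O–Si bonds (O2 and the side-chain CH2O) are cut last. Both hydroxyls carry the same silyl group, so one buffered fluoride treatment ends the synthesis. The demand is that the cleavage spares epoxide, enoate and both esters.

**36 ⇒ 25 + 34.** The C8–O acyl bond is cut, separating the oxirane acid from the carbocycle. The gain is convergence: the epoxide never meets enolates, hydride or 180 °C. The forward step must acylate a hindered alcohol lying cis to the lactone carbon without translactonisation, and O8 must be unmasked while O2 stays silylated.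

**34 ⇒ 32 ⇒ 31.** The carboxyl is taken back to CH2OH and the two epoxide C–O bonds to the alkene. The hydroxymethyl that becomes the carboxyl is the one cis to the methyl, so it is the allylic hydroxyl that steers a titanium–tartrate epoxidation. Both oxirane stereocentres then come from one reagent-controlled step; the demand is a geometrically pure alkene whose two CH2O arms are told apart.

**31 ⇒ 29 ⇒ 28 ⇒ 27 ⇒ 26.** The C–CH2OH bond is cut to an alkenyllithium and formaldehyde. The alkenyl iodide comes from α-iodination of the enal, which fixes the geometry, then reduction and silylation. One arm is silylated before the other exists, so no diol has to be desymmetrised. The halogen–lithium exchange must keep the alkene geometry.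

**25 ⇒ 24 ⇒ 21.** The O8–Si bond and the C11=C13 bond are cut; the methylene is added to the lactone enolate as a Mannich unit. This removes the Michael acceptor from all earlier steps. The demand is clean enolisation at C11 and a desilylation that distinguishes triethylsilyl from tert-butyldimethylsilyl.

**21 ⇒ 20.** The two ring alkenes are reconnected as the σ bonds C1–C4 and C5–C10, which is the thermal cycloreversion read backwards. The ten-membered ring is thereby traded for a ladder of one six-membered and two four-membered rings, and no macrocyclisation is needed. The lactone is closed before the opening on purpose. A trans-fused lactone forces O6 and C11 equatorial on the six-membered ring and so fixes the sense in which that ring twists as the ladder opens. The forward step must run through the chair-like pathway, must cleave ring B (C1, C10, C5, C4) and not ring A (C1–C4), and must stop before a Cope rearrangement.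

**20 ⇒ 18.** The C12–O6 bond is cut and C6 is returned to the ketone. The ketone is what the photochemistry needs; the alcohol is what the lock needs. The demand is hydride delivery to the C6 face opposite the fused four-membered ring.

**18 ⇒ 12 + 17.** C1–C10 and C4–C5 are cut, giving a cyclohexenone and a cyclobutene that each carry their stereocentres (C7/C8 and C2) from small-ring chemistry. The forward step must be head-to-head and give the cis,anti,cis ladder. The configurations of 12, 17 and 18 were checked atom by atom against 37 (C2 S, C7 R, C8 R) and are mutually consistent.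

**12 ⇒ 10 ⇒ 9 ⇒ 7.** The C5=C10 unsaturation is removed, the C6 carbonyl is taken back to an alcohol, and the C6–O/C7–H pair to an alkene. Syn addition of H–B anti to the allylic silyloxy group puts the C7 arm cis to O8 by mechanism. The improvement over a ketol route is that O8 is silylated before the acetate arm exists, so a free cis γ-hydroxy ester, which would close to the 8,12-lactone, never appears.

**7 ⇒ 4 + 5; 4 ⇒ 3 ⇒ 2 ⇒ 1.** The C7–C11 bond is cut to an alkenyl iodide and a zinc ester enolate. The iodide also makes the enone a well-differentiated substrate for catalytic asymmetric reduction, which sets C8. The coupling must be non-basic.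

**17 ⇒ 16 ⇒ 15 ⇒ 13.** The silyl ether, the carbinol C–H and the C4–CH3 bond are cut back to a vinylogous ester. The carbinol must be made without a free alkoxide and the cyclobutene kept cold.

## Other disconnections considered

**Alternative 1:** The cut is C2–C3, with C5–C10 re-formed. In the forward sense a [3,3] shift of a potassium alkoxide on a six-membered ring with cis alkenyl groups at C5 and C10 would give the ten-membered enolate, trapped as triflate A1.
- In its favour: oxyanion acceleration would let the ring expand at or below room temperature, far from the range where germacradienes rearrange. On that point it is better than the chosen plan.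
- Also better: O6 would already sit on the six-membered ring, so no late hydride reduction of C6 is needed.
- Equal: it avoids macrocyclisation, and a cis-dialkenyl chair inherently gives one Z and one E alkene.
- Against it here: the substrate needs two adjacent fully substituted ring carbons (the C5 carbinol and a C10 bearing methyl and a 2-alkoxyvinyl group), and C2 would be set only by enol-ether geometry and transition-state face.
- Against it in step economy: A1 would still need triflate reduction at C5, oxidation of C12 from the alcohol level, lactonisation and removal of four protecting groups of three kinds. The chosen plan is more convergent and sets C2 by reagent control in a small ring.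

**Alternative 2:** The cut is C7–C11. The enolate of the O6 phosphonoacetate in epoxide A4 would open the trans-7,8-epoxide at C7 with inversion to give phosphono lactone A2, ready for a Horner–Wadsworth–Emmons reaction with formaldehyde.
- In its favour: one stereospecific SN2 step would set C7, close the lactone, free O8 for acylation and carry the handle for the methylene group. In end-game economy it is better than steps 14 and 15 of the chosen route (no strong base, no O8 protecting group).
- Against it here: A4 is already the complete ten-membered diene with O2, O6 and both alkene geometries, so the main difficulty is left unsolved.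
- Mechanistic risks: a stabilised phosphonoacetate anion is a weak nucleophile for an unactivated epoxide, 6-endo attack at C8 competes with 5-exo attack at C7, and Lewis-acid activation would invite transannular attack by the ring alkenes.
- Comparison: it is a good way to finish a macrocycle and a poor way to make one, so overall the chosen plan is ahead.

**Alternative 3:** The cut is C1–C2. The Z-alkenyl iodide of seco compound A5 would add to its aldehyde through an alkenylchromium species (CrCl2 with catalytic NiCl2) to give macrocycle A3.
- In its favour: the Z geometry of C1=C10 and the E geometry of C4=C5 would be built into the open chain and retained. This removes the largest uncertainty of the chosen plan and is a point on which the alternative is better.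
- Also in its favour: lactone, enoate and the O8 silyl ether would already be in place, so A3 would be a few steps from the target and would meet the chosen route near 24.
- Against it here: closing a ten-membered ring is entropically and transannularly disfavoured (high dilution, large excess of chromium salt).
- C2 would be set only by the conformation of the closing ring, whereas the chosen plan sets it by catalyst control.
- The aldehyde of A5 is β,γ-unsaturated and prone to shift into conjugation.
- A5 needs a long linear synthesis with acyclic control of C6–C8. In ring formation, C2 control and length the chosen plan is ahead.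

Key step: step 11

Remark on the chemistry: the methyl-bearing carbon of 1 is racemic, so 3, 4 and 7–11 are pairs of epimers at that carbon (left undefined in their SMILES); they converge when it becomes sp2 in step 7. Compounds 1, 5, 13 and 26 are taken as catalogue compounds.

## Route

Step 1
Reactants: 1 5-methylcyclohex-2-en-1-one (racemic)
Product: 2 2-iodo-5-methylcyclohex-2-en-1-one
Conditions: I2, pyridine, CH2Cl2, 0 °C to rt
Reagents that add atoms: iodine, I-I
Why: Pyridine-mediated α-iodination of an enone (conjugate addition of pyridine, iodination of the enolate, E1cB loss of pyridine); it installs the handle for the later C7–C11 coupling and makes the carbonyl a well-differentiated substrate for the next reduction.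

Step 2
Reactants: 2 2-iodo-5-methylcyclohex-2-en-1-one
Product: 3 (1R)-2-iodo-5-methylcyclohex-2-en-1-ol (epimers at C5)
Conditions: (S)-2-methyl-CBS-oxazaborolidine (0.2 equiv), BH3·SMe2, THF, −20 °C; MeOH quench
Reagents that add atoms: none
Why: Corey–Bakshi–Shibata reduction; the iodoalkenyl carbon acts as the large group, so the (S)-catalyst should deliver hydride to give the (1R)-carbinol, the future C8; the remote methyl centre is carried as an epimeric pair.

Step 3
Reactants: 3 (1R)-2-iodo-5-methylcyclohex-2-en-1-ol
Product: 4 triethyl{[(1R)-2-iodo-5-methylcyclohex-2-en-1-yl]oxy}silane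
Conditions: Et3SiCl, imidazole, DMF, 0 °C
Reagents that add atoms: chlorotriethylsilane, CC[Si](Cl)(CC)CC
Why: Standard silylation of a secondary allylic alcohol; O8 is capped before the acetate arm exists, so a free cis γ-hydroxy ester never appears.

Step 4
Reactants: 4 triethyl{[(1R)-2-iodo-5-methylcyclohex-2-en-1-yl]oxy}silane; 5 methyl bromoacetate
Product: 7 methyl 2-[(6R)-4-methyl-6-[(triethylsilyl)oxy]cyclohex-1-en-1-yl]acetate, via bromo(2-methoxy-2-oxoethyl)zinc 6 (not isolated)
Conditions: Zn dust (Me3SiCl-activated), THF, 40 °C; then 4, Pd2(dba)3 (2.5 mol %), XPhos (10 mol %), THF, 60 °C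
Reagents that add atoms: none
Why: Negishi-type cross-coupling of a Reformatsky reagent (zinc ester enolate) with an alkenyl iodide under zerovalent palladium; the weakly basic zinc reagent leaves the allylic silyl ether alone and does not move the β,γ-alkene into conjugation.

Step 5
Reactants: 7 methyl 2-[(6R)-4-methyl-6-[(triethylsilyl)oxy]cyclohex-1-en-1-yl]acetate
Product: 9 methyl 2-[(1S,2R,6R)-2-hydroxy-4-methyl-6-[(triethylsilyl)oxy]cyclohexyl]acetate, via alkylborane 8 (not isolated)
Conditions: BH3·THF, THF, 0 °C; then 30% H2O2, aq NaOAc, 0 °C to rt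
Reagents that add atoms: hydrogen peroxide, OO
Why: Hydroboration–oxidation; boron adds to the less substituted C6 and, by syn addition on the face anti to the allylic silyloxy group, hydrogen is placed on C7 trans to O8, which sets C7 with the arm cis to O8; near-neutral oxidation with retention spares the ester.

Step 6
Reactants: 9 methyl 2-[(1S,2R,6R)-2-hydroxy-4-methyl-6-[(triethylsilyl)oxy]cyclohexyl]acetate
Product: 10 methyl 2-[(1R,6R)-4-methyl-2-oxo-6-[(triethylsilyl)oxy]cyclohexyl]acetate
Conditions: Dess–Martin periodinane, NaHCO3, CH2Cl2, 0 °C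
Reagents that add atoms: none
Why: Dess–Martin oxidation under bicarbonate buffer; neutral conditions avoid epimerisation of the now enolisable C7 and β-elimination of the silyloxy group.

Step 7
Reactants: 10 methyl 2-[(1R,6R)-4-methyl-2-oxo-6-[(triethylsilyl)oxy]cyclohexyl]acetate
Product: 12 methyl 2-[(1R,6R)-4-methyl-2-oxo-6-[(triethylsilyl)oxy]cyclohex-3-en-1-yl]acetate, via trimethylsilyl enol ether 11 (not isolated)
Conditions: LiN(i-Pr)2, Me3SiCl (internal quench), THF, −78 °C; then Pd(OAc)2 (1.1 equiv), MeCN, rt
Reagents that add atoms: none
Why: Saegusa–Ito dehydrogenation; kinetic deprotonation occurs at the C5 methylene (not at the hindered C7–H, whose enolate would expel the β-silyloxy group), and Pd(OAc)2 then forms the C5=C10 enone while being reduced to zerovalent palladium; the methyl-bearing stereocentre disappears, so 12 is one stereoisomer.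

Step 8
Reactants: 13 3-ethoxycyclobut-2-en-1-one
Product: 15 3-methylcyclobut-2-en-1-one, via 3-ethoxy-1-methylcyclobut-2-en-1-ol 14 (not isolated)
Conditions: MeLi, Et2O, −78 °C; then 1 M HCl, 0 °C
Reagents that add atoms: methyllithium, [Li]C
Why: 1,2-Addition to the vinylogous ester carbonyl, then acid hydrolysis of the enol ether with loss of water (Stork–Danheiser-type transposition) gives the 3-methyl enone; it is handled as a cold solution because it is volatile.

Step 9
Reactants: 15 3-methylcyclobut-2-en-1-one
Product: 16 (1S)-3-methylcyclobut-2-en-1-ol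
Conditions: (R)-2-methyl-CBS-oxazaborolidine (0.2 equiv), catecholborane, toluene, −78 °C; MeOH quench
Reagents that add atoms: none
Why: Corey–Bakshi–Shibata reduction with catecholborane (1,2-selective for enones); with the sp2 carbon as the larger group the (R)-catalyst should give the (S)-carbinol, the future C2, and the boron-bound oxygen avoids oxyanion-accelerated ring opening.

Step 10
Reactants: 16 (1S)-3-methylcyclobut-2-en-1-ol
Product: 17 tert-butyldimethyl{[(1S)-3-methylcyclobut-2-en-1-yl]oxy}silane
Conditions: t-BuMe2SiCl, imidazole, CH2Cl2, 0 °C; kept at or below 0 °C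
Reagents that add atoms: tert-butylchlorodimethylsilane, CC(C)(C)[Si](C)(C)Cl
Why: Silylation with imidazole as base (no alkoxide); the product is used promptly and cold because a 3-silyloxycyclobutene opens electrocyclically on warming.

Step 11
Reactants: 12 methyl 2-[(1R,6R)-4-methyl-2-oxo-6-[(triethylsilyl)oxy]cyclohex-3-en-1-yl]acetate; 17 tert-butyldimethyl{[(1S)-3-methylcyclobut-2-en-1-yl]oxy}silane
Product: 18 methyl 2-{3-[(tert-butyldimethylsilyl)oxy]-1,5-dimethyl-7-oxo-9-[(triethylsilyl)oxy]tricyclo[4.4.0.0(2,5)]decan-8-yl}acetate (head-to-head cis-anti-cis ladder; ring atoms 1–10 are C10, C1, C2, C3, C4, C5, C6, C7, C8, C9)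
Conditions: hν (366 nm, Pyrex), 17 (4 equiv), CH2Cl2, −40 °C, degassed; then basic Al2O3, 0 °C
Reagents that add atoms: none
Why: This is an enone–alkene [2+2] photocycloaddition, the light-driven half of a photo-thermal olefin metathesis, and the closest known case is the addition of 1-methylcyclobutene to 3-alkylcyclohex-2-enones. Excitation and intersystem crossing give the triplet enone, which bonds to the cyclobutene to form a triplet 1,4-biradical; after spin inversion, radical recombination closes the new four-membered ring (C1, C10, C5, C4), so that C1–C10 and C4–C5 are formed and a bicyclo[2.2.0]hexane results. The step needs head-to-head regiochemistry, and the substrate secures it sterically: the methyl-bearing C4 bonds to the unsubstituted C5 because the other orientation would join the two fully substituted carbons C4 and C10, and first bonding at the unhindered C1 leaves a tertiary radical at C4 and an α-keto radical at C5. C1 and C4 are cis because they are held in the four-membered ring; C5 and C10 end cis because the short alumina treatment epimerises any strained trans-fused adduct at C5. The cyclobutene approaches the enone face opposite the cis C8 silyloxy group and C7 arm, the enone approaches the cyclobutene face opposite its silyloxy group, and the small ring turns away from the six-membered ring, which gives the cis,anti,cis ladder. The cold, degassed solution and the excess of 17 hold back thermal ring opening of 17 and side reactions of the enone. C2, C7 and C8 are not touched.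

Step 12
Reactants: 18 ladder keto ester
Product: 20 trans-fused ladder γ-lactone (O6 on the face of the four-membered ring and trans to C11; 2-OTBS and 8-OTES kept), via hydroxy ester 19 (not isolated)
Conditions: NaBH4, MeOH/THF, −40 to 0 °C; then PPTS (cat.), toluene, 4 Å MS, 80 °C
Reagents that add atoms: none
Why: Hydride reduction, then acid-catalysed lactonisation; NaBH4 should attack C6 anti to the quaternary C4 of the fused four-membered ring (exo face of the bicyclo[4.2.0]octanone), which places O6 trans to the C7 arm, and the hydroxy ester then closes to the trans-fused lactone.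

Step 13
Reactants: 20 trans-fused ladder γ-lactone
Product: 21 (3aS,4R,6Z,8S,10E,11aR)-8-[(tert-butyldimethylsilyl)oxy]-6,10-dimethyl-4-[(triethylsilyl)oxy]-3a,4,5,8,9,11a-hexahydrocyclodeca[b]furan-2(3H)-one
Conditions: toluene (0.01 M, degassed, BHT), sealed base-washed tube, 180–190 °C
Reagents that add atoms: none
Why: Strain-driven thermal [2+2] cycloreversion of the bicyclo[2.2.0]hexane through a chair-like cyclohexane-1,4-diyl (formal σ2s+σ2a) cleaves C1–C4 and the doubly ring-shared C5–C10. The trans-lactone holds O6 and C11 equatorial, which puts C10–C1 equatorial and C5–C4 axial on the six-membered ring, so C9 is carried cis to C2 (Z-C1=C10) and C6 trans to C3 (E-C4=C5). The four ladder stereocentres vanish while C2, C6, C7 and C8 are kept.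

Step 14
Reactants: 21 saturated germacradienolide
Product: 24 (3aS,4R,6Z,8S,10E,11aR)-8-[(tert-butyldimethylsilyl)oxy]-6,10-dimethyl-3-methylidene-4-[(triethylsilyl)oxy]-3a,4,5,8,9,11a-hexahydrocyclodeca[b]furan-2(3H)-one, via Mannich base 22 (not isolated), via quaternary ammonium iodide 23 (not isolated)
Conditions: LiN(i-Pr)2, THF, −78 °C; CH2=NMe2+ I−, −78 to 0 °C; then MeI, MeOH, rt; then aq NaHCO3, EtOAc
Reagents that add atoms: N,N-dimethylmethyleneiminium iodide, C=[N+](C)C.[I-]
Why: Eschenmoser methylenation: the lactone enolate is aminomethylated (Mannich), the amine is quaternised and trimethylamine is eliminated to give the exocyclic enoate; C7 carries no leaving group, so the enolate cannot eliminate.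

Step 15
Reactants: 24 α-methylene lactone bis-silyl ether
Product: 25 (3aR,4R,6Z,8S,10E,11aR)-8-[(tert-butyldimethylsilyl)oxy]-4-hydroxy-6,10-dimethyl-3-methylidene-3a,4,5,8,9,11a-hexahydrocyclodeca[b]furan-2(3H)-one
Conditions: HF·pyridine, pyridine, THF, 0 °C
Reagents that add atoms: none
Why: Buffered HF·pyridine cleaves the triethylsilyl ether much faster than the secondary tert-butyldimethylsilyl ether; the weakly acidic medium avoids conjugate addition to the enoate and translactonisation.

Step 16
Reactants: 26 (E)-but-2-enal
Product: 27 (2Z)-2-iodobut-2-enal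
Conditions: I2, K2CO3, DMAP (cat.), THF/H2O, rt
Reagents that add atoms: iodine, I-I
Why: α-Iodination of an enal by amine-catalysed addition, iodination and elimination; the more stable (Z)-iodoenal, with methyl trans to the formyl group, should form, which fixes the alkene geometry of the side chain.

Step 17
Reactants: 27 (2Z)-2-iodobut-2-enal
Product: 28 (2Z)-2-iodobut-2-en-1-ol
Conditions: NaBH4, CeCl3·7H2O, MeOH, 0 °C
Reagents that add atoms: none
Why: Luche 1,2-reduction of the enal; no stereocentre is formed and the alkene geometry is kept.

Step 18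
Reactants: 28 (2Z)-2-iodobut-2-en-1-ol
Product: 29 tert-butyl{[(2Z)-2-iodobut-2-en-1-yl]oxy}dimethylsilane
Conditions: t-BuMe2SiCl, imidazole, DMF, rt
Reagents that add atoms: tert-butylchlorodimethylsilane, CC(C)(C)[Si](C)(C)Cl
Why: Silylation of the primary alcohol; this arm becomes the hydroxymethyl group of the side chain and is thereby told apart from the arm added next.

Step 19
Reactants: 29 tert-butyl{[(2Z)-2-iodobut-2-en-1-yl]oxy}dimethylsilane
Product: 31 (2E)-2-({[tert-butyl(dimethyl)silyl]oxy}methyl)but-2-en-1-ol, via alkenyllithium 30 (not isolated)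
Conditions: t-BuLi (2 equiv), Et2O, −78 °C; then (CH2O)n, −78 °C to rt
Reagents that add atoms: formaldehyde (from paraformaldehyde), C=O
Why: Iodine–lithium exchange with retention of alkene geometry, then hydroxymethylation with formaldehyde; the new free CH2OH is therefore cis to the methyl group.

Step 20
Reactants: 31 (2E)-2-({[tert-butyl(dimethyl)silyl]oxy}methyl)but-2-en-1-ol
Product: 32 [(2R,3R)-2-({[tert-butyl(dimethyl)silyl]oxy}methyl)-3-methyloxiran-2-yl]methanol
Conditions: Ti(OiPr)4 (10 mol %), L-(+)-diethyl tartrate (12 mol %), t-BuOOH, 4 Å MS, CH2Cl2, −20 °C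
Reagents that add atoms: tert-butyl hydroperoxide, CC(C)(C)OO
Why: Sharpless asymmetric epoxidation; the only free allylic hydroxyl directs, and L-(+)-tartrate should deliver oxygen to the face that gives the (2R,3R)-epoxide with methyl cis to the directing CH2OH, which sets both oxirane stereocentres.

Step 21
Reactants: 32 epoxy alcohol
Product: 34 (2R,3R)-2-({[tert-butyl(dimethyl)silyl]oxy}methyl)-3-methyloxirane-2-carboxylic acid, via epoxy aldehyde 33 (not isolated)
Conditions: TEMPO (cat.), PhI(OAc)2, MeCN/H2O, 0 °C to rt; acid used at once
Reagents that add atoms: water, O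
Why: Oxoammonium (TEMPO) oxidation with PhI(OAc)2 in aqueous acetonitrile takes the primary alcohol through the aldehyde hydrate to the acid without touching epoxide or silyl ether; the glycidic acid is used at once to avoid decarboxylation.

Step 22
Reactants: 25 C8 alcohol; 34 silylated oxirane acid
Product: 36 (3aR,4R,6Z,8S,10E,11aR)-8-[(tert-butyldimethylsilyl)oxy]-6,10-dimethyl-3-methylidene-2-oxo-2,3,3a,4,5,8,9,11a-octahydrocyclodeca[b]furan-4-yl (2R,3R)-2-({[tert-butyl(dimethyl)silyl]oxy}methyl)-3-methyloxirane-2-carboxylate, via mixed anhydride 35 (not isolated)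
Conditions: 34, 2,4,6-trichlorobenzoyl chloride, Et3N, toluene, 0 °C; then 25, DMAP, toluene, rt
Reagents that add atoms: none
Why: Yamaguchi esterification; DMAP attacks the mixed anhydride at the glycidic carbonyl (the aroyl carbonyl is shielded by its two ortho chlorines) and the acylpyridinium acylates the hindered C8 hydroxyl under mild base, with no change at any stereocentre.

Step 23
Reactants: 36 bis-silyl ester
Product: 37 (3aR,4R,6Z,8S,10E,11aR)-8-hydroxy-6,10-dimethyl-3-methylidene-2-oxo-2,3,3a,4,5,8,9,11a-octahydrocyclodeca[b]furan-4-yl (2R,3R)-2-(hydroxymethyl)-3-methyloxirane-2-carboxylate (the target)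
Conditions: HF·pyridine, pyridine, THF, 0 °C to rt
Reagents that add atoms: none
Why: Fluoride-mediated cleavage of both tert-butyldimethylsilyl ethers with buffered HF·pyridine, conditions under which epoxide, enoate and esters should persist; this gives the target.

## Compound list

1 | 5-methylcyclohex-2-en-1-one (racemic) | CC1CC=CC(=O)C1 | starting material
2 | 2-iodo-5-methylcyclohex-2-en-1-one | O=C1CC(C)CC=C1I | intermediate
3 | (1R)-2-iodo-5-methylcyclohex-2-en-1-ol (C5 epimers) | IC1=CCC(C)C[C@H]1O | intermediate
4 | triethyl{[(1R)-2-iodo-5-methylcyclohex-2-en-1-yl]oxy}silane | IC1=CCC(C)C[C@H]1O[Si](CC)(CC)CC | intermediate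
5 | methyl bromoacetate | COC(=O)CBr | starting material
6 | bromo(2-methoxy-2-oxoethyl)zinc | COC(=O)C[Zn]Br | intermediate
7 | methyl 2-[(6R)-4-methyl-6-[(triethylsilyl)oxy]cyclohex-1-en-1-yl]acetate | COC(=O)CC1=CCC(C)C[C@H]1O[Si](CC)(CC)CC | intermediate
8 | alkylborane from 7 (boron on C6, trans to the arm) | B[C@@H]1CC(C)C[C@@H](O[Si](CC)(CC)CC)[C@H]1CC(=O)OC | intermediate
9 | methyl 2-[(1S,2R,6R)-2-hydroxy-4-methyl-6-[(triethylsilyl)oxy]cyclohexyl]acetate | O[C@@H]1CC(C)C[C@@H](O[Si](CC)(CC)CC)[C@H]1CC(=O)OC | intermediate
10 | methyl 2-[(1R,6R)-4-methyl-2-oxo-6-[(triethylsilyl)oxy]cyclohexyl]acetate | O=C1CC(C)C[C@@H](O[Si](CC)(CC)CC)[C@H]1CC(=O)OC | intermediate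
11 | methyl 2-[(1R,6R)-4-methyl-6-[(triethylsilyl)oxy]-2-[(trimethylsilyl)oxy]cyclohex-2-en-1-yl]acetate | C[Si](C)(C)OC1=CC(C)C[C@@H](O[Si](CC)(CC)CC)[C@H]1CC(=O)OC | intermediate
12 | methyl 2-[(1R,6R)-4-methyl-2-oxo-6-[(triethylsilyl)oxy]cyclohex-3-en-1-yl]acetate | O=C1C=C(C)C[C@@H](O[Si](CC)(CC)CC)[C@H]1CC(=O)OC | intermediate
13 | 3-ethoxycyclobut-2-en-1-one | CCOC1=CC(=O)C1 | starting material
14 | 3-ethoxy-1-methylcyclobut-2-en-1-ol | CCOC1=CC(C)(O)C1 | intermediate
15 | 3-methylcyclobut-2-en-1-one | CC1=CC(=O)C1 | intermediate
16 | (1S)-3-methylcyclobut-2-en-1-ol | CC1=C[C@@H](O)C1 | intermediate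
17 | tert-butyldimethyl{[(1S)-3-methylcyclobut-2-en-1-yl]oxy}silane | CC1=C[C@@H](O[Si](C)(C)C(C)(C)C)C1 | intermediate
18 | head-to-head cis,anti,cis ladder keto ester (photoadduct) | O=C1[C@H](CC(=O)OC)[C@H](O[Si](CC)(CC)CC)C[C@@]2(C)[C@@H]3[C@@H](O[Si](C)(C)C(C)(C)C)C[C@]3(C)[C@@H]12 | intermediate
19 | ladder hydroxy ester (6-OH trans to the C7 arm) | COC(=O)C[C@@H]1[C@H](O[Si](CC)(CC)CC)C[C@@]2(C)[C@@H]3[C@@H](O[Si](C)(C)C(C)(C)C)C[C@]3(C)[C@H]2[C@H]1O | intermediate
20 | trans-fused ladder γ-lactone | O=C1C[C@@H]2[C@H](O[Si](CC)(CC)CC)C[C@@]3(C)[C@@H]4[C@@H](O[Si](C)(C)C(C)(C)C)C[C@]4(C)[C@H]3[C@H]2O1 | intermediate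
21 | (3aS,4R,6Z,8S,10E,11aR)-8-[(tert-butyldimethylsilyl)oxy]-6,10-dimethyl-4-[(triethylsilyl)oxy]-3a,4,5,8,9,11a-hexahydrocyclodeca[b]furan-2(3H)-one | C1C(=O)O[C@@H]2/C=C(\C)C[C@H](O[Si](C)(C)C(C)(C)C)/C=C(/C)C[C@@H](O[Si](CC)(CC)CC)[C@@H]12 | intermediate
22 | 3-[(dimethylamino)methyl] derivative of 21 (Mannich base, C11 epimers) | CN(C)CC1C(=O)O[C@@H]2/C=C(\C)C[C@H](O[Si](C)(C)C(C)(C)C)/C=C(/C)C[C@@H](O[Si](CC)(CC)CC)[C@@H]12 | intermediate
23 | trimethylammonium iodide of 22 | C[N+](C)(C)CC1C(=O)O[C@@H]2/C=C(\C)C[C@H](O[Si](C)(C)C(C)(C)C)/C=C(/C)C[C@@H](O[Si](CC)(CC)CC)[C@@H]12.[I-] | intermediate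
24 | (3aS,4R,6Z,8S,10E,11aR)-8-[(tert-butyldimethylsilyl)oxy]-6,10-dimethyl-3-methylidene-4-[(triethylsilyl)oxy]-3a,4,5,8,9,11a-hexahydrocyclodeca[b]furan-2(3H)-one | C=C1C(=O)O[C@@H]2/C=C(\C)C[C@H](O[Si](C)(C)C(C)(C)C)/C=C(/C)C[C@@H](O[Si](CC)(CC)CC)[C@@H]12 | intermediate
25 | (3aR,4R,6Z,8S,10E,11aR)-8-[(tert-butyldimethylsilyl)oxy]-4-hydroxy-6,10-dimethyl-3-methylidene-3a,4,5,8,9,11a-hexahydrocyclodeca[b]furan-2(3H)-one | C=C1C(=O)O[C@@H]2/C=C(\C)C[C@H](O[Si](C)(C)C(C)(C)C)/C=C(/C)C[C@@H](O)[C@@H]12 | intermediate
26 | (E)-but-2-enal | C/C=C/C=O | starting material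
27 | (2Z)-2-iodobut-2-enal | C/C=C(\I)C=O | intermediate
28 | (2Z)-2-iodobut-2-en-1-ol | C/C=C(\I)CO | intermediate
29 | tert-butyl{[(2Z)-2-iodobut-2-en-1-yl]oxy}dimethylsilane | C/C=C(\I)CO[Si](C)(C)C(C)(C)C | intermediate
30 | alkenyllithium from 29 (geometry retained) | C/C=C(\[Li])CO[Si](C)(C)C(C)(C)C | intermediate
31 | (2E)-2-({[tert-butyl(dimethyl)silyl]oxy}methyl)but-2-en-1-ol | C/C=C(\CO)CO[Si](C)(C)C(C)(C)C | intermediate
32 | [(2R,3R)-2-({[tert-butyl(dimethyl)silyl]oxy}methyl)-3-methyloxiran-2-yl]methanol | OC[C@]1(CO[Si](C)(C)C(C)(C)C)O[C@@H]1C | intermediate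
33 | (2R,3R)-2-({[tert-butyl(dimethyl)silyl]oxy}methyl)-3-methyloxirane-2-carbaldehyde | O=C[C@]1(CO[Si](C)(C)C(C)(C)C)O[C@@H]1C | intermediate
34 | (2R,3R)-2-({[tert-butyl(dimethyl)silyl]oxy}methyl)-3-methyloxirane-2-carboxylic acid | OC(=O)[C@]1(CO[Si](C)(C)C(C)(C)C)O[C@@H]1C | intermediate
35 | mixed anhydride of 34 with 2,4,6-trichlorobenzoic acid | O=C(OC(=O)[C@]1(CO[Si](C)(C)C(C)(C)C)O[C@@H]1C)c1c(Cl)cc(Cl)cc1Cl | intermediate
36 | 2-O-TBS ester of 25 with 34 (bis-silyl ether of the target) | C=C1C(=O)O[C@@H]2/C=C(\C)C[C@H](O[Si](C)(C)C(C)(C)C)/C=C(/C)C[C@@H](OC(=O)[C@]3(CO[Si](C)(C)C(C)(C)C)O[C@@H]3C)[C@@H]12 | intermediate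
37 | (3aR,4R,6Z,8S,10E,11aR)-8-hydroxy-6,10-dimethyl-3-methylidene-2-oxo-2,3,3a,4,5,8,9,11a-octahydrocyclodeca[b]furan-4-yl (2R,3R)-2-(hydroxymethyl)-3-methyloxirane-2-carboxylate | C=C1C(=O)O[C@@H]2/C=C(\C)C[C@H](O)/C=C(/C)C[C@@H](OC(=O)[C@]3(CO)O[C@@H]3C)[C@@H]12 | target

## Step count and least certain steps

Total step count: 23. Longest linear sequence: 14 steps (steps 1–7, 11–15, 22 and 23). The cyclobutene (steps 8–10) and the oxirane acid (steps 16–21) are side branches.

**Step 11 (key step).** The most likely failure is loss of regiocontrol when the biradical forms and closes, giving head-to-tail adducts. A weakly donating methyl on C4 electronically favours bonding of C4 to the enone β-carbon, and only the steric clash of two fully substituted carbons opposes it. Syn ladders and thermal ring opening of 17 can also erode the yield. The fallback replaces steric by acceptor control and sets out from 12.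
- Commercial 3-[(tert-butyldimethylsilyl)oxy]cyclobutan-1-one would be desymmetrised by enantioselective enolisation with a chiral lithium bis(1-phenylethyl)amide and PhNTf2 to (3S)-3-silyloxycyclobut-1-en-1-yl triflate F1.
- Palladium-catalysed hydroxycarbonylation (Pd(OAc)2, dppf, CO, KOAc, aqueous DMSO) would give (3S)-3-silyloxycyclobut-1-ene-1-carboxylic acid F2.
- An acceptor on C4 is known to direct that carbon to the enone α-carbon, so irradiation with 12 should give the head-to-head ladder keto acid F3.
- The conditions of step 12 would give the lactone acid F4, and BH3·THF would reduce only the carboxylic acid, to the neopentyl alcohol F5.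
- Phenyl chlorothionoformate and pyridine would give the thionocarbonate F6, and Barton–McCombie reduction (Bu3SnH at high concentration, AIBN) would return the route at 20.

**Step 13.** The most likely failure is leakage away from the chair-like pathway. The chair that the lactone enforces carries the C8 silyloxy group axial and syn to the C10 methyl, and the C2 silyloxy group axial on the diyl ring. A boat-like opening would give the E,E diene, which rearranges at once, and cleavage of ring A or a Cope shift of 21 at 180 °C would give elemane-type products.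

**Step 12.** The most likely failure is hydride delivery to the other face of C6. The exo face also carries the C7 arm and the C10 methyl, so discrimination from the face shielded by the four-membered ring may be small. The C6 epimer would then close to the cis lactone. The fallback corrects C6 by inversion at the C–O bond. It sets out from the cis-fused ladder lactone F7 (the 6-epimer of 20).
- LiOH in aqueous THF would open it to the hydroxy acid F8.
- Mitsunobu lactonisation (PPh3, DIAD) would close the ring with inversion at C6 and return the route at 20.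

**Step 9.** The most likely failure is low enantioselectivity, because the carbonyl is flanked by an sp2 CH and a CH2 of similar size; the cyclobutenol may also ring-open during work-up. The fallback replaces catalyst control by resolution and sets out from 15.
- Luche reduction would give racemic 3-methylcyclobut-2-en-1-ol F9.
- Candida antarctica lipase B with vinyl acetate should acylate the (R)-enantiomer to (1R)-3-methylcyclobut-2-en-1-yl acetate F10, leaving the (S)-alcohol, which is 16.
- Any residual wrong enantiomer would appear later as a separable diastereomer of 18.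

**Step 5.** The most likely failure is incomplete facial discrimination by the allylic silyloxy group, or boron at C7, giving the trans C7/C8 isomer or a tertiary alcohol. The fallback sets C7 by a stereospecific hydride shift and sets out from 7.
- HF·pyridine would give the allylic alcohol F11.
- VO(acac)2 and t-BuOOH would epoxidise syn to the hydroxyl, giving the epoxy alcohol F12.
- Et3SiCl and imidazole would give the epoxy silyl ether F13.
- BF3·OEt2 at −78 °C would open the epoxide at C7 with a 1,2-hydride shift from C6, anti to the departing oxygen (Meinwald rearrangement). This places the arm cis to O8 and makes the C6 ketone directly, returning the route at 10.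

## Further compounds

F1 | step 11 | (3S)-3-[(tert-butyldimethylsilyl)oxy]cyclobut-1-en-1-yl trifluoromethanesulfonate | O=S(=O)(OC1=C[C@@H](O[Si](C)(C)C(C)(C)C)C1)C(F)(F)F
F2 | step 11 | (3S)-3-[(tert-butyldimethylsilyl)oxy]cyclobut-1-ene-1-carboxylic acid | OC(=O)C1=C[C@@H](O[Si](C)(C)C(C)(C)C)C1
F3 | step 11 | head-to-head cis,anti,cis ladder keto ester with CO2H on C4 (C15 acid analogue of 18) | O=C1[C@H](CC(=O)OC)[C@H](O[Si](CC)(CC)CC)C[C@@]2(C)[C@@H]3[C@@H](O[Si](C)(C)C(C)(C)C)C[C@]3(C(=O)O)[C@@H]12
F4 | step 11 | trans-fused ladder lactone with CO2H on C4 (C15 acid analogue of 20) | O=C1C[C@@H]2[C@H](O[Si](CC)(CC)CC)C[C@@]3(C)[C@@H]4[C@@H](O[Si](C)(C)C(C)(C)C)C[C@]4(C(=O)O)[C@H]3[C@H]2O1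
F5 | step 11 | trans-fused ladder lactone with CH2OH on C4 | O=C1C[C@@H]2[C@H](O[Si](CC)(CC)CC)C[C@@]3(C)[C@@H]4[C@@H](O[Si](C)(C)C(C)(C)C)C[C@]4(CO)[C@H]3[C@H]2O1
F6 | step 11 | O-phenyl thionocarbonate of F5 | O=C1C[C@@H]2[C@H](O[Si](CC)(CC)CC)C[C@@]3(C)[C@@H]4[C@@H](O[Si](C)(C)C(C)(C)C)C[C@]4(COC(=S)Oc5ccccc5)[C@H]3[C@H]2O1
F7 | step 12 | cis-fused ladder γ-lactone (6-epimer of 20) | O=C1C[C@@H]2[C@H](O[Si](CC)(CC)CC)C[C@@]3(C)[C@@H]4[C@@H](O[Si](C)(C)C(C)(C)C)C[C@]4(C)[C@H]3[C@@H]2O1
F8 | step 12 | ladder hydroxy acid with 6-OH cis to the C7 arm | OC(=O)C[C@@H]1[C@H](O[Si](CC)(CC)CC)C[C@@]2(C)[C@@H]3[C@@H](O[Si](C)(C)C(C)(C)C)C[C@]3(C)[C@H]2[C@@H]1O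
F9 | step 9 | 3-methylcyclobut-2-en-1-ol (racemic) | CC1=CC(O)C1
F10 | step 9 | (1R)-3-methylcyclobut-2-en-1-yl acetate | CC1=C[C@H](OC(C)=O)C1
F11 | step 5 | methyl 2-[(6R)-6-hydroxy-4-methylcyclohex-1-en-1-yl]acetate | COC(=O)CC1=CCC(C)C[C@H]1O
F12 | step 5 | syn epoxy alcohol from F11 (epoxide oxygen cis to the hydroxyl) | COC(=O)C[C@]12O[C@H]1CC(C)C[C@H]2O
F13 | step 5 | triethylsilyl ether of F12 | COC(=O)C[C@]12O[C@H]1CC(C)C[C@H]2O[Si](CC)(CC)CC
A1 | alternative 1 | ten-membered 1(10),4-diene C5 enol triflate (6-OMOM, 2-OPMB, 8-OTBS, C12 as CH2CH2OTBS) | COCO[C@@H]1/C(OS(=O)(=O)C(F)(F)F)=C(\C)C[C@H](OCc2ccc(OC)cc2)/C=C(/C)C[C@@H](O[Si](C)(C)C(C)(C)C)[C@H]1CCO[Si](C)(C)C(C)(C)C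
A2 | alternative 2 | α-(diethoxyphosphoryl) trans-6,12-lactone with free 8-OH and 2-OTBS | CCOP(=O)(OCC)[C@@H]1C(=O)O[C@@H]2/C=C(\C)C[C@H](O[Si](C)(C)C(C)(C)C)/C=C(/C)C[C@@H](O)[C@@H]12
A3 | alternative 3 | 8-O-triethylsilyl α-methylene lactone with free 2-OH | C=C1C(=O)O[C@@H]2/C=C(\C)C[C@H](O)/C=C(/C)C[C@@H](O[Si](CC)(CC)CC)[C@@H]12
A4 | alternative 2 | O6 diethylphosphonoacetate of the ten-membered trans-7,8-epoxide | CCOP(=O)(OCC)CC(=O)O[C@@H]1/C=C(\C)C[C@H](O[Si](C)(C)C(C)(C)C)/C=C(/C)C[C@H]2O[C@H]12
A5 | alternative 3 | seco C2 aldehyde with Z-C1 alkenyl iodide on the α-methylene lactone | C=C1C(=O)O[C@H](/C=C(\C)CC=O)[C@H]1[C@H](O[Si](CC)(CC)CC)C/C(C)=C\I
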